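## The problem

The target is a biflavonoid with no stereocenter. A flavonol (3,7-dihydroxy-4'-methoxy) is joined through its C6 to C3' of a flavone (5-hydroxy-7,4'-dimethoxy) by a single aryl–aryl bond. That bond has only two ortho substituents (the flavonol O7 and the 4'-methoxy group of the flavone), so the axis rotates freely and no element of chirality has to be controlled. The difficulties are regiochemical: the biaryl bond must sit at C6 of the flavonol and not at C8, and six oxygens must end up as three methyl ethers and three free hydroxyls. The two phloroglucinol-type oxygens of the flavone, O5 and O7, differ only in that O5 is hydrogen-bonded to the C4 carbonyl. The 4-pyranone rings open or add nucleophiles under strongly basic conditions, the 3-hydroxy-4-keto and 5-hydroxy-4-keto units chelate metals, and the poly-β-carbonyl intermediates used here cyclize to pyranones in acid and decarboxylate as β-keto acids. The enabling feature is ring A of the flavone: C5, C7 and C8a carry oxygen and C4a carries the acyl carbon C4. This is the pattern a linear poly-β-carbonyl chain gives when its ester terminus is attacked by an internal carbanion, so ring A can be closed by forming the C4a–C8a bond in a Claisen condensation.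

## Retrosynthesis

**Benzyl ethers (19 from 18).** The last cut removes two benzyl groups from the flavonol oxygens O3 and O7 of 18. Benzyl is chosen because it survives carbonate, phosphate and palladium coupling and is removed by hydrogenolysis, which leaves the three methyl ethers and both chromone double bonds alone. The 5-hydroxyl of the flavone stays free throughout, since its hydrogen bond to C4=O protects it sufficiently.

**Biaryl bond (18 from 9 and 17).** The C6–C3' bond is cut next, giving the 3'-bromoflavone 9 and the flavonol boronate 17. This splits the molecule into two halves of equal size, each a finished flavonoid. It also keeps the flavonol, with its pyranone ring and benzyl ethers, away from the polyanion and acid chemistry that builds the flavone. Making the biaryl bond earlier, at the benzoate stage, would send a chromone through two steps with excess lithium amide and would place the uncertain ring-forming step on the full skeleton. The forward reaction is a Suzuki–Miyaura coupling of two ortho-alkoxy partners.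

**O7 methyl ether (9 from 8).** The O7–CH3 bond of the flavone is cut to the 5,7-dihydroxyflavone 8. A Claisen folding necessarily delivers both oxygens free, so they are differentiated afterwards. One equivalent of methylating agent should take the unchelated O7, and no other free hydroxyl is present at this stage.

**Ring C (8 from 7).** The O1–C2 bond is cut to the ortho-hydroxyaryl 1,3-diketone 7. The forward step is the acid cyclodehydration that ends every Baker–Venkataraman flavone synthesis. Because the trihydroxyphenyl ring of 7 is symmetric, either ortho hydroxyl gives the same flavone.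

**Ring A, the key cut (7 from 6).** The C4a–C8a bond is cut, which unfolds ring A into the methyl 3,5,7,9-tetraoxononanoate 6. Chain atoms C1 to C6 become C8a, C8, C7, C6, C5 and C4a, and chain atoms C7, C8 and C9 become C4, C3 and C2. This removes a ring and all three ring A oxygens as separate problems: they are the carbonyls of the chain. The forward reaction must make the C6 carbanion attack the ester carbon in preference to the aldol closures open to the same chain.

**Chain assembly (6 from 4 via 5; 4 from 2 and 3; 2 from 1).** The ester carbon is cut off as carbon dioxide, leading through the acid 5 to the tetraketone 4. The aryl ketone bond of 4 is cut to the triketone 2 and the commercial ester 3. Triketone 2 is the ring-opened form of 2,6-dimethyl-4H-pyran-4-one 1. Each forward step uses the terminal carbanion of a polyanion, the most reactive site, so no protecting group is needed on the chain. The aryl group carries only bromine and methoxy, so it is a robust spectator.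

**Flavonol half (17 from 16, 15, 12 and 13, 11, 10).** The C–B bond of 17 is cut to bromide 16 and the O3 benzyl group to flavonol 15. Ring C of the flavonol is cut at C2=C3, O1–C2 and C3–O to acetophenone 12 and 4-methoxybenzaldehyde 13, through chalcone 14. The forward reactions are a Claisen–Schmidt condensation and an Algar–Flynn–Oyamada oxidation. Bromide 12 comes from 11 by bromination para to the free hydroxyl, and 11 from 2,4-dihydroxyacetophenone 10 by benzylation of the unchelated hydroxyl. Ring A of the flavonol is therefore purchased, and only its C6 position has to be functionalized.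

## Roads not taken

**Alternative 1:** Ring A of the flavonol would be cut across C5–C6 and C4a–C8a. An aryl-substituted bis(silyloxy)diene A2 would add to but-3-yn-2-one A3, and loss of methanol with desilylation would give the 5-aryl-2,4-dihydroxyacetophenone A1.
- Merits: the cycloaddition fixes the aryl group at the future C6 with no reliance on the selectivity of an electrophilic bromination. The biaryl bond comes in with the diene, so no cross-coupling of two ortho-substituted partners is needed. In these two respects it is more certain than steps 8 and 12 of the chosen plan.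
- Weak points: the diene terminus that must bond carries an ortho-methoxyaryl group and is hindered. More seriously, the ring it builds is the one that can be bought as 10 with the correct oxygens in place. The flavone half would still have to be grown from the aryl bromide of A1 (carbonylation, diketone formation, cyclization) in the presence of the flavonol, making a long linear sequence.
- Comparison: the chosen plan reaches the same substitution pattern in two ordinary steps (bromination, Suzuki coupling) and reserves its new ring construction for the flavone ring, whose oxygen pattern is what needs solving.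

**Alternative 2:** The flavone C2=C3 bond would be cut. An aryl ester of the biaryl acid with a phenol bearing an ortho acylphosphorane, A5, would cyclize on heating by attack of the ylide carbon on the ester carbonyl, giving the tri-O-benzyl derivative A4 of the target with loss of triphenylphosphine oxide.
- Merits: ring A is purchased as a phloroglucinol derivative with O7 methylated and O5 benzylated, so there is neither a folding-mode question nor a selective methylation. The closure is neutral, and one hydrogenolysis finishes the synthesis. In certainty of ring formation this road is better than the chosen plan.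
- Weak points: it needs a differentiated 2-hydroxy-4-methoxy-6-benzyloxyacetophenone taken through α-bromination and phosphonium salt formation, and the biaryl acid with the flavonol attached. Aryl esters are sluggish Wittig partners, so the stabilized ylide needs prolonged heating during which acyl transfer can compete. The one uncertain step falls at the very end on the most valuable intermediate.
- Comparison: the chosen plan builds ring A from a pyranone that costs little, meets its uncertain step fourth on a simple bromoaryl substrate, and keeps both heterocycles complete before they are joined. It pays for this with one selective methylation and with a less predictable ring closure.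

**Alternative 3:** Four bonds of flavone ring A would be cut. Wolff rearrangement of the pyranonyl diazoketone A7 would give a ketene that adds methoxyethyne A8. Ring opening of the cyclobutenone and six-electron closure onto the pyranone would give the 5-hydroxy-7-methoxyflavone A6.
- Merits: O5 arrives free and O7 methylated from the bond-forming event itself. This is better than the chosen plan, which needs step 6 and relies on hydrogen bonding for selectivity.
- Weak points: the diazoketone must be made from a 4-oxopyran-2-carboxylic acid via its chloride. The photolysis takes place beside an aryl pyranone chromophore. The electrocyclization has to engage C3 of a cross-conjugated, electron-poor pyranone. The ynol ether is volatile and labile. After the key step the whole flavonol would have to be built from the bromide of A6, including an alkaline peroxide oxidation in the presence of a free 5-hydroxyflavone.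
- Comparison: the chosen plan uses routine reagents after the polyanion stage and has a convergent end game. It concedes the extra methylation step.

Key step: step 4

Remark: methyl 3-bromo-4-methoxybenzoate 3 is taken as a purchased material; it would also follow from 3-bromo-4-methoxybenzoic acid by one Fischer esterification. Compound 7 may exist partly as its cyclic hemiketal, which reacts in step 5 in the same way.

## Steps

Step 1
Reactants: 1 2,6-dimethyl-4H-pyran-4-one
Product: 2 heptane-2,4,6-trione
Conditions: Ba(OH)2·8H2O, H2O, rt; then cold 2 M HCl, Et2O extraction, 0 °C; used at once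
Reagents that add atoms: water, O
Why: Alkaline ring opening of a 4-pyranone: hydroxide adds at C2 and the ring opens by retro-oxa-Michael cleavage; the triketone is held as its barium enolate, which cannot recyclize, and is liberated cold.

Step 2
Reactants: 2 heptane-2,4,6-trione; 3 methyl 3-bromo-4-methoxybenzoate
Product: 4 1-(3-bromo-4-methoxyphenyl)octane-1,3,5,7-tetraone
Conditions: 2 (2.5 equiv), LiN(iPr)2 (7.5 equiv), THF, 0 °C; then 3 (1 equiv), −40 to 0 °C; cold aq HCl
Reagents that add atoms: none
Why: Claisen-type acylation of a 1,3,5-triketone trianion at its terminal carbanion, the most nucleophilic site; the product is deprotonated as it forms, so excess trianion is used, which also suppresses aroylation at the second terminus, and the low temperature with no free amide in excess leaves the aryl bromide untouched.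

Step 3
Reactants: 4 1-(3-bromo-4-methoxyphenyl)octane-1,3,5,7-tetraone
Product: 6 methyl 9-(3-bromo-4-methoxyphenyl)-3,5,7,9-tetraoxononanoate, via tetraketo acid 5 (not isolated)
Conditions: LiN(iPr)2 (5 equiv), THF, −78 to −20 °C; CO2, −78 °C; cold 1 M HCl, Et2O extraction at 0 °C; dried extract, Me3SiCHN2 (1.05 equiv), MeOH, 0 °C
Reagents that add atoms: carbon dioxide, O=C=O; trimethylsilyldiazomethane, C[Si](C)(C)C=[N+]=[N-]
Why: Carboxylation of a polyketone polyanion: the tetraanion (three internal methylenes and the terminal methyl) takes up CO2 at the terminal carbon only; the β-keto acid 5 is kept cold in solution and esterified with a titrated amount of the diazoalkane, which reacts with the carboxylic acid far faster than with the hydrogen-bonded enols.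

Step 4
Reactants: 6 methyl 9-(3-bromo-4-methoxyphenyl)-3,5,7,9-tetraoxononanoate
Product: 7 1-(3-bromo-4-methoxyphenyl)-3-(2,4,6-trihydroxyphenyl)propane-1,3-dione
Conditions: Mg(OMe)2 (8 equiv), MeOH, rt to 50 °C, Ar; then cold 1 M HCl
Reagents that add atoms: none
Why: Mg(OMe)2 turns 6 into a magnesium polyenolate in which all methylenes are deprotonated reversibly; the carbanion at chain C6, flanked by the C5 and C7 carbonyls, adds to the ester carbon C1, methoxide leaves (intramolecular Claisen condensation), and the 2-acylcyclohexane-1,3,5-trione tautomerizes at once to the phloroglucinol. The closest known reaction type is the magnesium-alkoxide-induced Claisen cyclization of 3,5,7-triketo esters to acylphloroglucinols, the laboratory counterpart of chalcone synthase folding. The one ring formed, the carbocycle that becomes flavone ring A, closes in a 6-(enolexo)-exo-trig mode and creates the C6–C1 bond, which is C4a–C8a of the flavone. No stereocenter arises. The step needs chemoselectivity for acyl substitution at the ester over the aldol closures C2 to C7, C4 to C9 and C8 to C3. In the chelated polyenolate the ketone carbonyls carry the enolate charge and are poor electrophiles, while the ester keeps a leaving group; aldol adducts can revert, whereas methoxide loss followed by aromatization and deprotonation to the phloroglucinolate cannot. The anhydrous medium prevents saponification to the carboxylate, which could only follow the aldol paths; these factors favour the Claisen mode without guaranteeing it. The two ortho hydroxyls of the new ring are equivalent, so the later choice of C8a raises no regiochemical question.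

Step 5
Reactants: 7 1-(3-bromo-4-methoxyphenyl)-3-(2,4,6-trihydroxyphenyl)propane-1,3-dione
Product: 8 2-(3-bromo-4-methoxyphenyl)-5,7-dihydroxy-4H-chromen-4-one
Conditions: H2SO4 (cat.), AcOH, 90 °C
Reagents that add atoms: none
Why: Acid-catalysed cyclodehydration of an ortho-hydroxyaryl 1,3-diketone, the closing stage of the Baker–Venkataraman flavone synthesis: a phenolic hydroxyl adds to the aryl ketone (6-exo-trig) and the hemiketal loses water; both ortho hydroxyls give the same flavone.

Step 6
Reactants: 8 2-(3-bromo-4-methoxyphenyl)-5,7-dihydroxy-4H-chromen-4-one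
Product: 9 2-(3-bromo-4-methoxyphenyl)-5-hydroxy-7-methoxy-4H-chromen-4-one
Conditions: Me2SO4 (1.05 equiv), K2CO3 (1.2 equiv), acetone, reflux
Reagents that add atoms: dimethyl sulfate, COS(=O)(=O)OC
Why: Williamson ether synthesis under weak base: the 7-hydroxyl is the more acidic, unchelated phenol, while the 5-hydroxyl is held in a hydrogen bond to the C4 carbonyl, so one equivalent of reagent should methylate O7 only.

Step 7
Reactants: 10 1-(2,4-dihydroxyphenyl)ethanone
Product: 11 1-[4-(benzyloxy)-2-hydroxyphenyl]ethanone
Conditions: BnBr (1.05 equiv), K2CO3, acetone, reflux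
Reagents that add atoms: benzyl bromide, BrCc1ccccc1
Why: Williamson benzylation; the 2-hydroxyl is hydrogen-bonded to the acetyl carbonyl and the 4-hydroxyl, para to acetyl, is the more acidic, so carbonate and one equivalent of benzyl bromide should alkylate O4 only.

Step 8
Reactants: 11 1-[4-(benzyloxy)-2-hydroxyphenyl]ethanone
Product: 12 1-[4-(benzyloxy)-5-bromo-2-hydroxyphenyl]ethanone
Conditions: NBS (1.0 equiv), MeCN, 0 °C to rt
Reagents that add atoms: N-bromosuccinimide, O=C1CCC(=O)N1Br
Why: Electrophilic aromatic bromination; C5 is para to the free hydroxyl, ortho to the benzyloxy group and less hindered than C3, which lies between both oxygens, and under non-acidic conditions the activated ring reacts faster than the acetyl methyl.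

Step 9
Reactants: 12 1-[4-(benzyloxy)-5-bromo-2-hydroxyphenyl]ethanone; 13 4-methoxybenzaldehyde
Product: 15 7-(benzyloxy)-6-bromo-3-hydroxy-2-(4-methoxyphenyl)-4H-chromen-4-one, via chalcone 14 (not isolated)
Conditions: NaOH (aq), EtOH, rt; then H2O2 (30% aq), 0 °C to rt; aq HCl
Reagents that add atoms: hydrogen peroxide, OO
Why: Claisen–Schmidt condensation gives the (E)-chalcone 14, and the Algar–Flynn–Oyamada reaction with alkaline hydrogen peroxide converts it into the flavonol (oxygenation at the α-carbon, phenoxide closure onto the β-carbon, oxidation of the dihydroflavonol); without a 6'-substituent the flavonol is favoured over the aurone.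

Step 10
Reactants: 15 7-(benzyloxy)-6-bromo-3-hydroxy-2-(4-methoxyphenyl)-4H-chromen-4-one
Product: 16 3,7-bis(benzyloxy)-6-bromo-2-(4-methoxyphenyl)-4H-chromen-4-one
Conditions: BnBr (1.3 equiv), K2CO3, DMF, 60 °C
Reagents that add atoms: benzyl bromide, BrCc1ccccc1
Why: Williamson benzylation of the 3-hydroxyl, the only acidic OH left; carbonate in DMF at 60 °C breaks its hydrogen bond to the carbonyl.

Step 11
Reactants: 16 3,7-bis(benzyloxy)-6-bromo-2-(4-methoxyphenyl)-4H-chromen-4-one
Product: 17 3,7-bis(benzyloxy)-2-(4-methoxyphenyl)-6-(4,4,5,5-tetramethyl-1,3,2-dioxaborolan-2-yl)-4H-chromen-4-one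
Conditions: B2pin2 (1.2 equiv), Pd(dppf)Cl2 (5 mol%), KOAc (3 equiv), 1,4-dioxane, 90 °C
Reagents that add atoms: bis(pinacolato)diboron, CC1(C)OB(OC1(C)C)B1OC(C)(C)C(C)(C)O1
Why: Miyaura borylation: oxidative addition of the aryl bromide to zerovalent palladium, acetate-assisted transmetalation with the diboron reagent and reductive elimination; acetate is too weak a base to start Suzuki homocoupling, and the fully protected flavonol offers no chelating group.

Step 12
Reactants: 9 2-(3-bromo-4-methoxyphenyl)-5-hydroxy-7-methoxy-4H-chromen-4-one; 17 3,7-bis(benzyloxy)-2-(4-methoxyphenyl)-6-(4,4,5,5-tetramethyl-1,3,2-dioxaborolan-2-yl)-4H-chromen-4-one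
Product: 18 3,7-bis(benzyloxy)-6-[5-(5-hydroxy-7-methoxy-4-oxo-4H-chromen-2-yl)-2-methoxyphenyl]-2-(4-methoxyphenyl)-4H-chromen-4-one
Conditions: Pd(OAc)2 (5 mol%), SPhos (10 mol%), K3PO4 (3 equiv), 1,4-dioxane/H2O, 90 °C
Reagents that add atoms: none
Why: Suzuki–Miyaura coupling; the electron-rich biaryl phosphine supports oxidative addition into the ortho-methoxy aryl bromide and transmetalation of the ortho-alkoxy boronate, the new biaryl has only two ortho substituents, and the hydrogen-bonded 5-hydroxyl tolerates phosphate base.

Step 13
Reactants: 18 3,7-bis(benzyloxy)-6-[5-(5-hydroxy-7-methoxy-4-oxo-4H-chromen-2-yl)-2-methoxyphenyl]-2-(4-methoxyphenyl)-4H-chromen-4-one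
Product: 19 3,7-dihydroxy-6-[5-(5-hydroxy-7-methoxy-4-oxo-4H-chromen-2-yl)-2-methoxyphenyl]-2-(4-methoxyphenyl)-4H-chromen-4-one
Conditions: H2 (1 atm), Pd/C (10%), THF/MeOH, rt
Reagents that add atoms: none
Why: Catalytic hydrogenolysis of the two benzyl ethers; aryl methyl ethers and the chromone C2=C3 bonds are not reduced at 1 atm and room temperature, and no halogen remains.

## Compound list

1 | 2,6-dimethyl-4H-pyran-4-one | Cc1cc(=O)cc(C)o1 | starting material
2 | heptane-2,4,6-trione | CC(=O)CC(=O)CC(C)=O | intermediate
3 | methyl 3-bromo-4-methoxybenzoate | COC(=O)c1ccc(OC)c(Br)c1 | starting material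
4 | 1-(3-bromo-4-methoxyphenyl)octane-1,3,5,7-tetraone | COc1ccc(C(=O)CC(=O)CC(=O)CC(C)=O)cc1Br | intermediate
5 | 9-(3-bromo-4-methoxyphenyl)-3,5,7,9-tetraoxononanoic acid | COc1ccc(C(=O)CC(=O)CC(=O)CC(=O)CC(=O)O)cc1Br | intermediate
6 | methyl 9-(3-bromo-4-methoxyphenyl)-3,5,7,9-tetraoxononanoate | COC(=O)CC(=O)CC(=O)CC(=O)CC(=O)c1ccc(OC)c(Br)c1 | intermediate
7 | 1-(3-bromo-4-methoxyphenyl)-3-(2,4,6-trihydroxyphenyl)propane-1,3-dione | O=C(CC(=O)c1ccc(OC)c(Br)c1)c1c(O)cc(O)cc1O | intermediate
8 | 2-(3-bromo-4-methoxyphenyl)-5,7-dihydroxy-4H-chromen-4-one | COc1ccc(-c2cc(=O)c3c(O)cc(O)cc3o2)cc1Br | intermediate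
9 | 2-(3-bromo-4-methoxyphenyl)-5-hydroxy-7-methoxy-4H-chromen-4-one | COc1cc(O)c2c(=O)cc(-c3ccc(OC)c(Br)c3)oc2c1 | intermediate
10 | 1-(2,4-dihydroxyphenyl)ethanone | CC(=O)c1ccc(O)cc1O | starting material
11 | 1-[4-(benzyloxy)-2-hydroxyphenyl]ethanone | CC(=O)c1ccc(OCc2ccccc2)cc1O | intermediate
12 | 1-[4-(benzyloxy)-5-bromo-2-hydroxyphenyl]ethanone | CC(=O)c1cc(Br)c(OCc2ccccc2)cc1O | intermediate
13 | 4-methoxybenzaldehyde | COc1ccc(C=O)cc1 | starting material
14 | (E)-1-[4-(benzyloxy)-5-bromo-2-hydroxyphenyl]-3-(4-methoxyphenyl)prop-2-en-1-one | COc1ccc(/C=C/C(=O)c2cc(Br)c(OCc3ccccc3)cc2O)cc1 | intermediate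
15 | 7-(benzyloxy)-6-bromo-3-hydroxy-2-(4-methoxyphenyl)-4H-chromen-4-one | COc1ccc(-c2oc3cc(OCc4ccccc4)c(Br)cc3c(=O)c2O)cc1 | intermediate
16 | 3,7-bis(benzyloxy)-6-bromo-2-(4-methoxyphenyl)-4H-chromen-4-one | COc1ccc(-c2oc3cc(OCc4ccccc4)c(Br)cc3c(=O)c2OCc2ccccc2)cc1 | intermediate
17 | 3,7-bis(benzyloxy)-2-(4-methoxyphenyl)-6-(4,4,5,5-tetramethyl-1,3,2-dioxaborolan-2-yl)-4H-chromen-4-one | COc1ccc(-c2oc3cc(OCc4ccccc4)c(B4OC(C)(C)C(C)(C)O4)cc3c(=O)c2OCc2ccccc2)cc1 | intermediate
18 | 3,7-bis(benzyloxy)-6-[5-(5-hydroxy-7-methoxy-4-oxo-4H-chromen-2-yl)-2-methoxyphenyl]-2-(4-methoxyphenyl)-4H-chromen-4-one | COc1ccc(-c2oc3cc(OCc4ccccc4)c(-c4cc(-c5cc(=O)c6c(O)cc(OC)cc6o5)ccc4OC)cc3c(=O)c2OCc2ccccc2)cc1 | intermediate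
19 | 3,7-dihydroxy-6-[5-(5-hydroxy-7-methoxy-4-oxo-4H-chromen-2-yl)-2-methoxyphenyl]-2-(4-methoxyphenyl)-4H-chromen-4-one | COc1ccc(-c2oc3cc(O)c(-c4cc(-c5cc(=O)c6c(O)cc(OC)cc6o5)ccc4OC)cc3c(=O)c2O)cc1 | target

## Step count and least certain steps

Total: 13 steps. Longest linear sequence: 8 steps (1, 2, 3, 4, 5, 6, 12, 13, starting from 1). The flavonol arm (steps 7 to 11) joins at step 12.

**Step 4 (key step).** The chain may fold by aldol addition instead of Claisen condensation. Closure from C2 onto the C7 ketone is the most likely competitor, because C7 is not an aryl ketone as it is in the shorter triketo esters. It would be followed by dehydration to a resorcylate, and acid during work-up could also close a pyranone.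
Fallback: the flavone is made without folding a chain. Starting from 3, a crossed Claisen condensation with the dilithium salt of purchased 1-(2-hydroxy-4,6-dimethoxyphenyl)ethanone (LiN(SiMe3)2, THF) should give 1-(3-bromo-4-methoxyphenyl)-3-(2-hydroxy-4,6-dimethoxyphenyl)propane-1,3-dione F1. Acid cyclodehydration (H2SO4, AcOH) should give 2-(3-bromo-4-methoxyphenyl)-5,7-dimethoxy-4H-chromen-4-one F2. BCl3 in CH2Cl2 at low temperature should cleave only the methyl ether peri to the carbonyl, through the boron chelate, and so return to the route at 9.

**Step 2.** The product tetraketone is more acidic than the reagent, and it has a second terminal methyl. Proton transfer may therefore stop the acylation early, a second aroylation may occur at the far terminus, and residual amide may metalate the ring next to bromine.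
Fallback: the pyranone is used as a masked triketone with a single carbanion. Starting from 1 and 3, the lateral lithium enolate of 1 (LiN(SiMe3)2, THF, −78 °C) is acylated to 2-[2-(3-bromo-4-methoxyphenyl)-2-oxoethyl]-6-methyl-4H-pyran-4-one F3. The pyranone ring is then opened with aqueous Ba(OH)2 as in step 1, returning to the route at 4.

**Step 3.** The β-keto acid 5 may decarboxylate during the acidic work-up, the acidified chain may cyclize to a pyranone, and the diazoalkane may O-methylate an enol.
Fallback: the order of chain construction is reversed, so that the labile acid is a small, inexpensive compound. Starting from 2, the trianion is carboxylated to 3,5,7-trioxooctanoic acid F4, which is esterified to methyl 3,5,7-trioxooctanoate F5. The tetraanion of the ester (LiN(iPr)2, THF) is then aroylated at its terminal carbon with 3, returning to the route at 6.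

**Step 12.** Boronate 17 is electron-rich (boron para to the ring oxygen and ortho to a benzyloxy group) and may lose boron by protonolysis faster than it transmetalates. The 5-hydroxy-4-keto unit of 9 may also bind palladium.
Fallback: the roles of the partners are exchanged. Starting from 9, Miyaura borylation (B2pin2, Pd(dppf)Cl2, KOAc) should give 5-hydroxy-7-methoxy-2-[4-methoxy-3-(4,4,5,5-tetramethyl-1,3,2-dioxaborolan-2-yl)phenyl]-4H-chromen-4-one F6, a less electron-rich boronate. It is coupled with bromide 16 under the conditions of step 12, returning to the route at 18.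

## Further compounds

F1 | step 4 | 1-(3-bromo-4-methoxyphenyl)-3-(2-hydroxy-4,6-dimethoxyphenyl)propane-1,3-dione | COc1cc(O)c(C(=O)CC(=O)c2ccc(OC)c(Br)c2)c(OC)c1
F2 | step 4 | 2-(3-bromo-4-methoxyphenyl)-5,7-dimethoxy-4H-chromen-4-one | COc1cc(OC)c2c(=O)cc(-c3ccc(OC)c(Br)c3)oc2c1
F3 | step 2 | 2-[2-(3-bromo-4-methoxyphenyl)-2-oxoethyl]-6-methyl-4H-pyran-4-one | COc1ccc(C(=O)Cc2cc(=O)cc(C)o2)cc1Br
F4 | step 3 | 3,5,7-trioxooctanoic acid | CC(=O)CC(=O)CC(=O)CC(=O)O
F5 | step 3 | methyl 3,5,7-trioxooctanoate | COC(=O)CC(=O)CC(=O)CC(C)=O
F6 | step 12 | 5-hydroxy-7-methoxy-2-[4-methoxy-3-(4,4,5,5-tetramethyl-1,3,2-dioxaborolan-2-yl)phenyl]-4H-chromen-4-one | COc1cc(O)c2c(=O)cc(-c3ccc(OC)c(B4OC(C)(C)C(C)(C)O4)c3)oc2c1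
A1 | alternative 1 | 1-[5-(5-bromo-2-methoxyphenyl)-2,4-dihydroxyphenyl]ethanone | CC(=O)c1cc(-c2cc(Br)ccc2OC)c(O)cc1O
A2 | alternative 1 | 4-(5-bromo-2-methoxyphenyl)-1-methoxy-1,3-bis(trimethylsilyloxy)buta-1,3-diene (double-bond geometry left open) | COC(O[Si](C)(C)C)=CC(O[Si](C)(C)C)=Cc1cc(Br)ccc1OC
A3 | alternative 1 | but-3-yn-2-one | CC(=O)C#C
A4 | alternative 2 | 3,7-bis(benzyloxy)-6-[5-(5-(benzyloxy)-7-methoxy-4-oxo-4H-chromen-2-yl)-2-methoxyphenyl]-2-(4-methoxyphenyl)-4H-chromen-4-one | COc1ccc(-c2oc3cc(OCc4ccccc4)c(-c4cc(-c5cc(=O)c6c(OCc7ccccc7)cc(OC)cc6o5)ccc4OC)cc3c(=O)c2OCc2ccccc2)cc1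
A5 | alternative 2 | 3-(benzyloxy)-5-methoxy-2-[(triphenylphosphoranylidene)acetyl]phenyl 3-[3,7-bis(benzyloxy)-2-(4-methoxyphenyl)-4-oxo-4H-chromen-6-yl]-4-methoxybenzoate | COc1cc(OCc2ccccc2)c(C(=O)C=P(c2ccccc2)(c2ccccc2)c2ccccc2)c(OC(=O)c2ccc(OC)c(-c3cc4c(=O)c(OCc5ccccc5)c(-c5ccc(OC)cc5)oc4cc3OCc3ccccc3)c2)c1
A6 | alternative 3 | 2-[3-(2,4-bis(benzyloxy)-5-bromophenyl)-4-methoxyphenyl]-5-hydroxy-7-methoxy-4H-chromen-4-one | COc1cc(O)c2c(=O)cc(-c3ccc(OC)c(-c4cc(Br)c(OCc5ccccc5)cc4OCc4ccccc4)c3)oc2c1
A7 | alternative 3 | 2-[3-(2,4-bis(benzyloxy)-5-bromophenyl)-4-methoxyphenyl]-6-(2-diazoacetyl)-4H-pyran-4-one | COc1ccc(-c2cc(=O)cc(C(=O)C=[N+]=[N-])o2)cc1-c1cc(Br)c(OCc2ccccc2)cc1OCc1ccccc1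
A8 | alternative 3 | methoxyethyne | COC#C
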